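**Plan**
1. Numbering follows the acetogenin chain, C1 (≡CH) to C15 (ethyl CH3). The oxocene ring is O, C7, C8, C9, C10, C11=C12, C13. Retrosynthetic cuts: C3=C4 (enyne cross-metathesis), C6–Cl (from C6–OH with inversion), C5–C6 (allylation of a C6 aldehyde), then C8–C9 and C10–C11 together.
2. Enabling feature: C8 (ring CH2) and C11 (alkene CH) flank the C9–C10 glycol. A C8–C11 bond would split the eight-membered ring into a cis-2,6-disubstituted pyran (O, C7, C8, C11, C12, C13) and a cyclobutane (C8–C11). With C11 as a latent ketone and a carboxyl helper on C8, that pyran is the enol of a β-keto acid, i.e. a pyran-fused dioxinone.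
3. Forward order: dioxinone side chain (C11–C15), then the pyran ring (Prins-type closure, C7–C8), then the cyclobutane by [2+2] photocycloaddition with vinylene carbonate. Retro-aldol cleavage of C8–C11 follows, a two-carbon ring expansion to the oxocane. The helpers are then removed (acetone ketal, C8 carboxyl, C11 ketone to C11=C12, carbonate), and the side chain C1–C5 is added last.
4. Stereochemistry: C13 comes from a catalytic asymmetric vinylogous Mukaiyama aldol, and C7 is set cis to C13 by a chair-like oxocarbenium closure. C9 and C10 come from addition of the cis-locked C2 unit anti to the C7 substituent; C10 is then inverted by Mitsunobu acetylation to give the trans-diacetate. C6 comes from catalyst-controlled allylation followed by Appel inversion. C11=C12 is Z by ring constraint and C3=C4 is Z from enyne cross-metathesis.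

Key step: step 4

Assumption: (tert-butyldiphenylsilyloxy)acetaldehyde is taken as purchasable. The carboxyl-bearing C8 of the ring-expanded acid forms as an epimer mixture that decarboxylation erases, so it is left undefined in the SMILES.

**Step 1**
Reactants: 1 2,2,6-trimethyl-4H-1,3-dioxin-4-one
Product: 3 2,2-dimethyl-6-methylene-4-(trimethylsilyloxy)-1,3-diox-4-ene, via lithium dienolate 2 (not isolated)
Conditions: LDA (commercial solution), THF, −78 °C; TMSCl, −78 to 0 °C
Reagents that add atoms: chlorotrimethylsilane, C[Si](C)(C)Cl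
Why: γ-Deprotonation of the vinylogous ester gives the cross-conjugated dienolate, which is silylated on oxygen (silyl dienol ether formation), and no stereocentre is formed.

**Step 2**
Reactants: 3 silyl dienol ether; 4 propanal
Product: 6 (R)-6-(2-hydroxybutyl)-2,2-dimethyl-4H-1,3-dioxin-4-one, via trimethylsilyl ether 5 (not isolated)
Conditions: Ti(OiPr)4 (10 mol %), (S)-BINOL (10 mol %), 4 Å MS, THF, −78 °C to rt; then 1 M HCl, THF, 0 °C
Reagents that add atoms: none
Why: In this catalytic asymmetric vinylogous Mukaiyama aldol reaction the Ti–(S)-BINOL Lewis acid binds propanal and exposes one face to the γ-carbon of 3, which should set C13 as R (same facial sense as the Ti–BINOL allylation of step 13), and mild acid removes the transferred silyl group.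

**Step 3**
Reactants: 6 (R)-hydroxy dioxinone; 7 2-[(tert-butyldiphenylsilyl)oxy]acetaldehyde
Product: 8 (5R,7R)-5-{[(tert-butyldiphenylsilyl)oxy]methyl}-7-ethyl-2,2-dimethyl-7,8-dihydro-4H,5H-pyrano[4,3-d][1,3]dioxin-4-one (chain C7 R, C13 R, cis)
Conditions: Sc(OTf)3 (10 mol %), CaSO4, CH2Cl2, −10 °C to rt
Reagents that add atoms: none
Why: Condensation gives an oxocarbenium ion at C7 that is captured by the nucleophilic α-carbon (C8) of the dioxinone in a Prins-type 6-endo cyclisation through a chair with ethyl and CH2OTBDPS equatorial, so C7 is set cis to C13, and proton loss restores the dioxinone chromophore.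

**Step 4**
Reactants: 8 pyran-fused dioxinone; 9 vinylene carbonate (1,3-dioxol-2-one)
Product: 11 ring-expanded keto acid (oxocane with CH2OTBDPS on C7, CO2H on C8, cis cyclic carbonate on C9/C10, ketone at C11, ethyl on C13; 7R,9R,10R,13R), via propellane photoadduct 10 (not isolated)
Conditions: 9 (15 equiv), hν (medium-pressure Hg lamp, Pyrex), MeCN/acetone 9:1, 0 °C; evaporate; TsOH·H2O (0.2 equiv), THF/H2O 10:1, 45 °C
Reagents that add atoms: none
Why: Excitation gives the dioxinone triplet, which adds to 9 through a 1,4-biradical that collapses to the cyclobutane C8–C9–C10–C11, so C8–C9 and C10–C11 form in one photochemical event; acid then hydrolyses the acyl ketal, and the freed C11 cyclobutanol, vicinal to the C8 carboxyl, opens by retro-aldol cleavage of the shared C8–C11 bond. The closest known reaction type is the de Mayo reaction in its dioxinone photocycloaddition–fragmentation form, known for eight-membered carbocycles, combined with the known use of vinylene carbonate as 2π partner for enones and unsaturated lactones. The four-membered ring closes by intermolecular [2+2] cycloaddition (biradical recombination), whereas the eight-membered ring is not closed end to end but arises by two-carbon ring expansion when the bond common to pyran and cyclobutane breaks, which avoids the entropic and transannular cost of a medium-ring closure. C9 and C10 are held cis to each other by the five-membered ring of 9, and their sense relative to C7 and C13 should follow from approach to the face of 8 opposite the CH2OTBDPS group on C7 (next to reacting C8) with the carbonate turned away from the pyran ring, whose axial C7–H and C13–H line that face, toward the hydrogen-free O–C(=O) edge of the dioxanone. C8 and C11 are transient stereocentres that are erased on cleavage (C11 becomes C=O, C8 later CH2), so ring-fusion isomers converge. The step needs facial and orientational selectivity (secured as above), no regioselectivity because 9 is symmetric, and cleavage of C8–C11 rather than C10–C11, which is secured because only C8 carries the carboxyl acceptor; the carbonate, silyl ether and ring ether tolerate the acid.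

**Step 5**
Reactants: 11 keto acid
Product: 12 (7R,9R,10R,13R)-ketone (oxocan-11-one with CH2OTBDPS on C7, cis C9/C10 cyclic carbonate, ethyl on C13)
Conditions: 9-mesityl-10-methylacridinium tetrafluoroborate (5 mol %), PhSSPh (10 mol %), iPr2NEt (20 mol %), CF3CH2OH, 450 nm LEDs, rt
Reagents that add atoms: none
Why: In this photoredox hydrodecarboxylation the carboxylate is oxidised by the excited acridinium, loses CO2 and the secondary C8 radical takes hydrogen from the thiol cocatalyst faster than any β-C–O scission, so both C8 epimers converge on the CH2 group and the activating helper is gone.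

**Step 6**
Reactants: 12 ketone
Product: 13 (7R,9R,10R,13R,11E)-enol triflate (C11–OTf, C11=C12)
Conditions: KHMDS added to 12 and N-(5-chloropyridin-2-yl)bis(trifluoromethanesulfonimide), THF, −78 °C
Reagents that add atoms: N-(5-chloropyridin-2-yl)bis(trifluoromethanesulfonimide), O=S(=O)(N(c1ccc(Cl)cn1)S(=O)(=O)C(F)(F)F)C(F)(F)F
Why: Kinetic enolisation of an α-oxygenated ketone should occur at the unhindered, non-oxygenated C12H2, and in situ O-sulfonylation (enol triflate formation) traps the ring-constrained Z enolate before β-elimination can set in.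

**Step 7**
Reactants: 13 enol triflate carbonate
Product: 14 (7R,9R,10R,13R,11E)-enol triflate cis-9,10-diol
Conditions: K2CO3 (0.2 equiv), MeOH, 0 °C, short contact
Reagents that add atoms: none
Why: Base-catalysed transesterification of the strained five-membered carbonate is fast at 0 °C and is placed here so that the allylic C10–O is a hydroxyl and not a leaving group for zerovalent palladium in the next step.

**Step 8**
Reactants: 14 enol triflate diol
Product: 15 (2R,4R,5S,8R,6Z)-2-{[(tert-butyldiphenylsilyl)oxy]methyl}-8-ethyl-3,4,5,8-tetrahydro-2H-oxocine-4,5-diol (chain 7R,9R,10S,13R; cis-diol)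
Conditions: Pd(OAc)2 (5 mol %), PPh3 (10 mol %), HCO2H, Et3N, DMF, 50 °C
Reagents that add atoms: none
Why: In this palladium-catalysed formate reduction of an enol triflate, oxidative addition, formate decarboxylation to a palladium hydride and reductive elimination replace OTf by H with retention, which gives the Z C11=C12 alkene imposed by the ring.

**Step 9**
Reactants: 15 cis-diol
Product: 16 (7R,9R,10R,13R)-10-acetoxy-9-hydroxy oxocene (trans)
Conditions: AcOH (1.2 equiv), PPh3, DIAD, THF, 0 °C to rt
Reagents that add atoms: acetic acid, CC(=O)O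
Why: In this Mitsunobu reaction the allylic C10 oxyphosphonium ion is displaced by acetate much faster than the homoallylic C9 one, with clean SN2 inversion that turns the cis-glycol into the trans arrangement, and the cis C9–OH cannot close an epoxide.

**Step 10**
Reactants: 16 hydroxy acetate
Product: 17 (2R,4R,5R,8R,6Z)-2-{[(tert-butyldiphenylsilyl)oxy]methyl}-8-ethyl-3,4,5,8-tetrahydro-2H-oxocine-4,5-diyl diacetate
Conditions: Ac2O, pyridine, DMAP (cat.), CH2Cl2, rt
Reagents that add atoms: acetic anhydride, CC(=O)OC(C)=O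
Why: DMAP-catalysed acylation of the remaining secondary alcohol proceeds with retention at C9.

**Step 11**
Reactants: 17 silyl ether diacetate
Product: 18 (2R,4R,5R,8R,6Z)-8-ethyl-2-(hydroxymethyl)-3,4,5,8-tetrahydro-2H-oxocine-4,5-diyl diacetate
Conditions: HF·pyridine, THF/pyridine, 0 °C to rt
Reagents that add atoms: none
Why: Fluoride-mediated desilylation under buffered acidic conditions frees the C6 alcohol without touching acetates or the alkene.

**Step 12**
Reactants: 18 primary alcohol
Product: 19 (2R,4R,5R,8R,6Z)-8-ethyl-2-formyl-3,4,5,8-tetrahydro-2H-oxocine-4,5-diyl diacetate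
Conditions: Dess–Martin periodinane, CH2Cl2, rt; used directly
Reagents that add atoms: none
Why: Dess–Martin oxidation is neutral and fast, so the α-alkoxy aldehyde should be obtained without epimerisation at C7.

**Step 13**
Reactants: 19 aldehyde
Product: 21 (6S,7R,9R,10R,13R)-homoallylic alcohol (C6–OH, allyl = C3–C5), via tributylstannyl ether 20 (not isolated)
Conditions: allyltributylstannane, Ti(OiPr)4 (10 mol %), (S)-BINOL (20 mol %), 4 Å MS, CH2Cl2, −20 °C; aq NaHCO3
Reagents that add atoms: allyltributylstannane, C=CC[Sn](CCCC)(CCCC)CCCC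
Why: In this Keck asymmetric allylation the (S)-BINOL–titanium catalyst directs the allyl group to the aldehyde face that gives 6S, matched with the polar Felkin–Anh preference of the α-alkoxy aldehyde for the 6,7-anti product.

**Step 14**
Reactants: 21 homoallylic alcohol
Product: 22 (6R,7R,9R,10R,13R)-chloride
Conditions: CCl4, P(n-C8H17)3, toluene, 80 °C
Reagents that add atoms: tetrachloromethane, ClC(Cl)(Cl)Cl
Why: In this Appel-type chlorination chloride displaces the alkoxyphosphonium ion by SN2 with inversion (6S to 6R), and the electron-rich trialkylphosphine favours direct displacement over participation of the ring oxygen.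

**Step 15**
Reactants: 23 vinyl bromide; 24 (triisopropylsilyl)acetylene
Product: 25 (but-3-en-1-yn-1-yl)triisopropylsilane
Conditions: PdCl2(PPh3)2 (2 mol %), CuI (4 mol %), Et3N, THF, 0 °C to rt
Reagents that add atoms: none
Why: Sonogashira coupling of a vinyl halide with a terminal alkyne gives the conjugated enyne partner.

**Step 16**
Reactants: 22 chloride; 25 silyl enyne
Product: 26 (3Z)-triisopropylsilyl-protected target
Conditions: 25 (4 equiv), second-generation Grubbs catalyst (10 mol %), CH2Cl2, 40 °C
Reagents that add atoms: none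
Why: Cross-metathesis of a terminal alkene with a conjugated enyne is known to favour the Z enyne because the slim alkynyl group tolerates the cis metallacyclobutane, and the ring alkene, branched at both allylic positions, should stay a spectator.

**Step 17**
Reactants: 26 silyl enyne
Product: 27 (2R,4R,5R,8R,6Z)-2-[(1R,3Z)-1-chlorohex-3-en-5-yn-1-yl]-8-ethyl-3,4,5,8-tetrahydro-2H-oxocine-4,5-diyl diacetate (target)
Conditions: TBAF, AcOH (1:1), THF, 0 °C to rt
Reagents that add atoms: none
Why: Buffered fluoride cleaves the C(sp)–Si bond (protodesilylation) while the acetic acid suppresses acetate cleavage and elimination of the C6 chloride.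

**Compound list**
1 | 2,2,6-trimethyl-4H-1,3-dioxin-4-one | CC1=CC(=O)OC(C)(C)O1 | starting material
2 | lithium dienolate of 1 | C=C1C=C([O-])OC(C)(C)O1.[Li+] | intermediate
3 | 2,2-dimethyl-6-methylene-4-(trimethylsilyloxy)-1,3-diox-4-ene | C=C1C=C(O[Si](C)(C)C)OC(C)(C)O1 | intermediate
4 | propanal | CCC=O | starting material
5 | (R)-2,2-dimethyl-6-[2-(trimethylsilyloxy)butyl]-4H-1,3-dioxin-4-one | CC[C@@H](O[Si](C)(C)C)CC1=CC(=O)OC(C)(C)O1 | intermediate
6 | (R)-6-(2-hydroxybutyl)-2,2-dimethyl-4H-1,3-dioxin-4-one | CC[C@@H](O)CC1=CC(=O)OC(C)(C)O1 | intermediate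
7 | 2-[(tert-butyldiphenylsilyl)oxy]acetaldehyde | O=CCO[Si](c1ccccc1)(c1ccccc1)C(C)(C)C | starting material
8 | (5R,7R)-5-{[(tert-butyldiphenylsilyl)oxy]methyl}-7-ethyl-2,2-dimethyl-7,8-dihydro-4H,5H-pyrano[4,3-d][1,3]dioxin-4-one | CC[C@@H]1CC2=C([C@H](CO[Si](c3ccccc3)(c3ccccc3)C(C)(C)C)O1)C(=O)OC(C)(C)O2 | intermediate
9 | vinylene carbonate (1,3-dioxol-2-one) | O=C1OC=CO1 | starting material
10 | propellane photoadduct: cyclobutane C8–C9–C10–C11 on the face of the pyran trans to CH2OTBDPS, carbonate on the cyclobutane face that carries the dioxanone | CC[C@@H]1C[C@]23OC(C)(C)OC(=O)[C@@]2([C@H](CO[Si](c5ccccc5)(c5ccccc5)C(C)(C)C)O1)[C@H]4OC(=O)O[C@@H]34 | intermediate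
11 | (7R,9R,10R,13R)-keto acid, oxocane with C8–CO2H (epimers), cis C9/C10 carbonate, C11 ketone | CC[C@@H]1CC(=O)[C@@H]2OC(=O)O[C@@H]2C(C(=O)O)[C@H](CO[Si](c3ccccc3)(c3ccccc3)C(C)(C)C)O1 | intermediate
12 | (7R,9R,10R,13R)-ketone, cis C9/C10 carbonate | CC[C@@H]1CC(=O)[C@@H]2OC(=O)O[C@@H]2C[C@H](CO[Si](c3ccccc3)(c3ccccc3)C(C)(C)C)O1 | intermediate
13 | (7R,9R,10R,13R,11E)-C11 enol triflate, cis carbonate | CC[C@@H]1/C=C(OS(=O)(=O)C(F)(F)F)\[C@@H]2OC(=O)O[C@@H]2C[C@H](CO[Si](c3ccccc3)(c3ccccc3)C(C)(C)C)O1 | intermediate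
14 | (7R,9R,10R,13R,11E)-C11 enol triflate, cis-9,10-diol | CC[C@@H]1/C=C(OS(=O)(=O)C(F)(F)F)\[C@H](O)[C@H](O)C[C@H](CO[Si](c2ccccc2)(c2ccccc2)C(C)(C)C)O1 | intermediate
15 | (2R,4R,5S,8R,6Z)-2-{[(tert-butyldiphenylsilyl)oxy]methyl}-8-ethyl-3,4,5,8-tetrahydro-2H-oxocine-4,5-diol | CC[C@@H]1/C=C\[C@H](O)[C@H](O)C[C@H](CO[Si](c2ccccc2)(c2ccccc2)C(C)(C)C)O1 | intermediate
16 | (2R,4R,5R,8R,6Z)-2-{[(tert-butyldiphenylsilyl)oxy]methyl}-8-ethyl-4-hydroxy-3,4,5,8-tetrahydro-2H-oxocin-5-yl acetate | CC[C@@H]1/C=C\[C@@H](OC(C)=O)[C@H](O)C[C@H](CO[Si](c2ccccc2)(c2ccccc2)C(C)(C)C)O1 | intermediate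
17 | (2R,4R,5R,8R,6Z)-2-{[(tert-butyldiphenylsilyl)oxy]methyl}-8-ethyl-3,4,5,8-tetrahydro-2H-oxocine-4,5-diyl diacetate | CC[C@@H]1/C=C\[C@@H](OC(C)=O)[C@H](OC(C)=O)C[C@H](CO[Si](c2ccccc2)(c2ccccc2)C(C)(C)C)O1 | intermediate
18 | (2R,4R,5R,8R,6Z)-8-ethyl-2-(hydroxymethyl)-3,4,5,8-tetrahydro-2H-oxocine-4,5-diyl diacetate | CC[C@@H]1/C=C\[C@@H](OC(C)=O)[C@H](OC(C)=O)C[C@H](CO)O1 | intermediate
19 | (2R,4R,5R,8R,6Z)-8-ethyl-2-formyl-3,4,5,8-tetrahydro-2H-oxocine-4,5-diyl diacetate | CC[C@@H]1/C=C\[C@@H](OC(C)=O)[C@H](OC(C)=O)C[C@H](C=O)O1 | intermediate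
20 | tributylstannyl ether of 21 | C=CC[C@H](O[Sn](CCCC)(CCCC)CCCC)[C@H]1C[C@@H](OC(C)=O)[C@H](OC(C)=O)/C=C\[C@@H](CC)O1 | intermediate
21 | (2R,4R,5R,8R,6Z)-8-ethyl-2-[(1S)-1-hydroxybut-3-en-1-yl]-3,4,5,8-tetrahydro-2H-oxocine-4,5-diyl diacetate | C=CC[C@H](O)[C@H]1C[C@@H](OC(C)=O)[C@H](OC(C)=O)/C=C\[C@@H](CC)O1 | intermediate
22 | (2R,4R,5R,8R,6Z)-2-[(1R)-1-chlorobut-3-en-1-yl]-8-ethyl-3,4,5,8-tetrahydro-2H-oxocine-4,5-diyl diacetate | C=CC[C@@H](Cl)[C@H]1C[C@@H](OC(C)=O)[C@H](OC(C)=O)/C=C\[C@@H](CC)O1 | intermediate
23 | vinyl bromide | C=CBr | starting material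
24 | (triisopropylsilyl)acetylene | C#C[Si](C(C)C)(C(C)C)C(C)C | starting material
25 | (but-3-en-1-yn-1-yl)triisopropylsilane | C=CC#C[Si](C(C)C)(C(C)C)C(C)C | intermediate
26 | (2R,4R,5R,8R,6Z)-2-[(1R,3Z)-1-chloro-6-(triisopropylsilyl)hex-3-en-5-yn-1-yl]-8-ethyl-3,4,5,8-tetrahydro-2H-oxocine-4,5-diyl diacetate | CC(C)[Si](C#C/C=C\C[C@@H](Cl)[C@H]1C[C@@H](OC(C)=O)[C@H](OC(C)=O)/C=C\[C@@H](CC)O1)(C(C)C)C(C)C | intermediate
27 | (2R,4R,5R,8R,6Z)-2-[(1R,3Z)-1-chlorohex-3-en-5-yn-1-yl]-8-ethyl-3,4,5,8-tetrahydro-2H-oxocine-4,5-diyl diacetate | C#C/C=C\C[C@@H](Cl)[C@H]1C[C@@H](OC(C)=O)[C@H](OC(C)=O)/C=C\[C@@H](CC)O1 | target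

Total step count: 17. Longest linear sequence: 16 (steps 1–14, 16, 17; step 15 is a one-step side branch).

**Steps most likely to fail**

**Step 4.** Addition to the tetrasubstituted C8=C11 double bond may be slow and lose out to photodimerisation of 9. Facial or orientational selectivity may also be poor.
- The fallback sets out from 7 and comes back at 17. It closes the ring at C11=C12 by metathesis instead of expanding a pyran.
- Keck allylation of 7 with allyltributylstannane and Ti(OiPr)4/(R)-BINOL would give (R)-1-[(tert-butyldiphenylsilyl)oxy]pent-4-en-2-ol F1.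
- The copper alkoxide of F1 (n-BuLi, CuI) would be allylated with (E)-pent-2-enyl tert-butyl carbonate under [Ir(cod)Cl]2 and a chiral phosphoramidite. This gives the branched (R)-pent-1-en-3-yl ether F2, with C13 set by the ligand.
- OsO4 (cat.)/NMO on the less hindered, non-allylic-ether alkene would give the terminal diol F3, and NaIO4 would give the C9 aldehyde F4.
- Syn-selective γ-alkoxyallylboration follows, with the (Z)-reagent made from allyl methoxymethyl ether, s-BuLi, (−)-Ipc2BOMe and BF3·OEt2. It would give the threo (9R,10R) 10-O-methoxymethyl diene alcohol F5.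
- Ring-closing metathesis (second-generation Grubbs catalyst, CH2Cl2, high dilution) would give the 10-O-methoxymethyl oxocenol F6, and HCl/MeOH would give the trans-9,10-diol F7.
- Ac2O, pyridine and DMAP would then give 17.

**Step 6.** Enolisation may go toward C10 with loss of the carbonate by β-elimination, or the C12 enolate may lose the ring oxygen by β-elimination.
- The fallback sets out from 12 and comes back at 15. It makes the alkene by dehydration, without any enolate.
- NaBH4/CeCl3 (MeOH/THF, −78 °C) would give the C11 alcohol F8.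
- Ph2S[OC(CF3)2Ph]2 (CH2Cl2, 0 °C) would dehydrate it toward the non-oxygenated C12 to the oxocene cyclic carbonate F9.
- K2CO3/MeOH would then give 15.

**Step 9.** Displacement may occur at the wrong hydroxyl, acetate may attack C12 in an SN2′ sense, or elimination to the diene may intervene.
- The fallback sets out from 15 and comes back at 17. It uses neighbouring-group chemistry instead of an oxyphosphonium displacement.
- MeC(OMe)3 with PPTS (cat.) in CH2Cl2 would give the cyclic orthoacetate F10.
- Heating F10 in dry AcOH with KOAc would ionise it to the cis-fused acetoxonium ion. Acetate opens this ion at the allylic C10 with inversion, as in the second stage of the Prévost reaction, and this gives 17 directly.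

**Further compounds**
F1 | step 4 | (R)-1-[(tert-butyldiphenylsilyl)oxy]pent-4-en-2-ol | CC(C)(C)[Si](c1ccccc1)(c1ccccc1)OC[C@H](O)CC=C
F2 | step 4 | (R)-pent-1-en-3-yl ether of F1 (7R,13R) | CC[C@H](C=C)O[C@@H](CO[Si](c1ccccc1)(c1ccccc1)C(C)(C)C)CC=C
F3 | step 4 | terminal diol from the homoallylic alkene of F2 (carbinol centre undefined) | CC[C@H](C=C)O[C@@H](CO[Si](c1ccccc1)(c1ccccc1)C(C)(C)C)CC(O)CO
F4 | step 4 | C9 aldehyde (7R,13R) | CC[C@H](C=C)O[C@@H](CO[Si](c1ccccc1)(c1ccccc1)C(C)(C)C)CC=O
F5 | step 4 | (7R,9R,10R,13R) 10-O-methoxymethyl diene alcohol | CC[C@H](C=C)O[C@@H](CO[Si](c1ccccc1)(c1ccccc1)C(C)(C)C)C[C@@H](O)[C@H](OCOC)C=C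
F6 | step 4 | (7R,9R,10R,13R,11Z) 10-O-methoxymethyl oxocenol | CC[C@@H]1/C=C\[C@@H](OCOC)[C@H](O)C[C@H](CO[Si](c2ccccc2)(c2ccccc2)C(C)(C)C)O1
F7 | step 4 | (2R,4R,5R,8R,6Z)-2-{[(tert-butyldiphenylsilyl)oxy]methyl}-8-ethyl-3,4,5,8-tetrahydro-2H-oxocine-4,5-diol (trans) | CC[C@@H]1/C=C\[C@@H](O)[C@H](O)C[C@H](CO[Si](c2ccccc2)(c2ccccc2)C(C)(C)C)O1
F8 | step 6 | C11 alcohol of 12 (C11 undefined), cis C9/C10 carbonate | CC[C@@H]1CC(O)[C@@H]2OC(=O)O[C@@H]2C[C@H](CO[Si](c3ccccc3)(c3ccccc3)C(C)(C)C)O1
F9 | step 6 | (11Z)-oxocene cis C9/C10 cyclic carbonate | CC[C@@H]1/C=C\[C@@H]2OC(=O)O[C@@H]2C[C@H](CO[Si](c3ccccc3)(c3ccccc3)C(C)(C)C)O1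
F10 | step 9 | cyclic orthoacetate of 15 (orthoester carbon undefined) | CC[C@@H]1/C=C\[C@@H]2OC(C)(OC)O[C@@H]2C[C@H](CO[Si](c3ccccc3)(c3ccccc3)C(C)(C)C)O1
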